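## The problem

Compound 10, bis(2,3,6-tribromo-4,5-dihydroxyphenyl)methane, is two identical hexasubstituted benzene rings joined by one CH2 group. It has no stereocentre, so the task is purely one of constitution. In each ring C1 carries the bridge, C2, C3 and C6 carry bromine, and C4 and C5 carry the catechol hydroxyls (this numbering is used throughout). No ring position is free, and every substituent has to be placed without a regiochemical gamble, twice in one molecule. Stereocentres occur only in saturated intermediates; none can steer another and all vanish on aromatisation, so they may be carried as mixtures. Three elements are fragile: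

- the free catechols, which are oxidised to ortho-quinones by air in base or by surplus halogen;
- the diarylmethane link, because C1 lies para to the C4 hydroxyl and can suffer ipso attack by an electrophile with loss of the benzyl group;
- the aryl bromides, which do not survive hydrogenation, so every reductive operation must come before bromine enters.

The enabling feature is that C4 and C5, the vicinal oxygenated carbons, map onto the two carbons of an oxalate, while C3–C2–C1–C6 maps onto the α, β, β′ and α′ carbons of an adipate that carries the bridge on a β carbon. A double Claisen condensation of these partners closes the ring with the oxygens already para and meta to the bridge. It also leaves the two adipate ester carbons on C3 and C6, each ortho to a hydroxyl, where ipso-bromodecarboxylation can later exchange them for bromine; C2 remains the only ring CH, para to the C5 hydroxyl.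

## Retrosynthesis

**C–Br bonds (10 back to 9).** The three C–Br bonds of each ring are cut first. C3–Br and C6–Br are traced to C–CO2H groups ortho to the hydroxyls, and C2–Br to a C–H para to the C5 hydroxyl. This leads to 5,5'-methylenebis(2,3-dihydroxyterephthalic acid) 9. The carboxyl groups cost nothing, since the ring construction delivers them, and they keep the catechol electron-poor and hard to oxidise until the end. Compound 9 is halogen-free. The forward reaction must perform six electrophilic brominations, four of them with loss of CO2, without oxidising the catechols or cleaving the Ar–CH2–Ar bond.

**Ester C–O bonds and ring hydrogens (9 back to 8 and 7).** Ester hydrolysis relates 9 to the tetraethyl ester 8. Adding two hydrogens across C1–C2 of each ring relates 8 to tetraethyl 5,5'-methylenebis(2,3-dioxocyclohexane-1,4-dicarboxylate) 7. Stepping down to the cyclohexane-1,2-dione level is preferred over staying aromatic because it makes the ring accessible by plain carbonyl condensation. The forward reaction is a dehydrogenation that must leave the benzylic CH2 and the esters alone.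

**Key disconnection (7 back to 4 and 5).** In both rings C3–C4 and C5–C6 are cut, four C–C bonds in all. This releases two molecules of diethyl oxalate 5 and the open-chain tetraethyl 3,3'-methylenebis(hexanedioate) 4. The neighbouring cut at C4–C5 would call for an acyloin-type coupling of a branched eight-carbon diester with no obvious source. The oxalate cut uses a symmetrical two-carbon unit, so no regiochemistry arises, and the precursor is acyclic and symmetrical. The forward reaction must make each adipate unit react with its own oxalate through both α-carbons, via the open-chain bis(ethoxalyl) tetraester 6, rather than with another chain.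

**Adipate units (4 back to 3 and 2).** Esterification relates 4 to the tetra-acid 3. Each 3-substituted adipic acid unit of 3 is the oxidative cleavage product of a 4-substituted cyclohexanol, so reconnecting the two carboxyl carbons of each unit gives 4,4'-methylenebis(cyclohexan-1-ol) 2. Because the substituent sits at C4 of the ring, both α C–C bonds are equivalent and the cleavage can give only one constitution. A stepwise chain assembly by alkylation or conjugate addition would need several C–C bond formations for the same 13-carbon skeleton.

**Saturated rings (2 back to 1).** Adding three equivalents of hydrogen to each ring of 4,4'-methylenediphenol 1 gives 2. Compound 1 already contains the CH2 bridge and an oxygen para to it, which fixes the branch at C3 of each adipate. Overall, ring carbons C1 and C2 of each phenol are excised as the future carboxyl carbons and replaced by the dioxygenated two-carbon unit of 5. The hydrogenation is the only reductive step and precedes all halogen.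

## Roads not taken

**Alternative 1: bis-aryne vicinal dibromination.**
- Cut: the C2–Br and C3–Br bonds of both rings, back to an aryne across C2–C3.
- Key step: CsF would unmask the arynes from the bis(ortho-silylaryl triflate) A2, bis[4,5-dimethoxy-2-(trifluoromethanesulfonyloxy)-3-(trimethylsilyl)phenyl]methane. Bromide and a Br+ donor (Bu4NBr with CBr4) would add across each aryne to give bis(2,3-dibromo-4,5-dimethoxyphenyl)methane A1.
- Merits: the rings stay aromatic throughout. The contiguous C2/C3 bromine pair, the most crowded one for electrophilic substitution, is installed without relying on directing effects. Only C6 bromination and ether cleavage would remain after A1, one step fewer than the chosen plan needs after its key step.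
- Weak points: A2 needs an extra phenolic oxygen at C2 and a silicon at C3 on each ring. Building this twice on a diarylmethane is likely to take more steps than the entire chosen route. Vicinal dihalogenation of arynes competes with protonation. It would have to succeed on two arynes in one molecule, each flanked by a methoxy group and by an acidic diarylmethane CH2.
- Comparison: this road is better in avoiding the oxidation-level detour and the nitric acid step. The chosen plan sets against it commodity starting materials, substituent positions fixed by chain connectivity, and no step that depends on trapping a short-lived intermediate twice.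

**Alternative 2: dibromocarbene ring expansion.**
- Cut: C2–C3 and C3–C4, removing C3 with its bromine from each ring.
- Key step: dibromocarbene (CHBr3, KOt-Bu) would add to one enol ether double bond of each ring of bis[3,4-bis(trimethylsilyloxy)cyclopenta-2,4-dien-1-yl]methane A4, the silyl enol ether of 4,4'-methylenebis(cyclopentane-1,2-dione) A5. Opening of the dibromocyclopropane with loss of bromide and tautomerisation would give bis(3-bromo-4,5-dihydroxyphenyl)methane A3.
- Merits: the arene and one C–Br bond per ring arise in the same step, so no separate dehydrogenation is needed. The catechol is fixed para and meta to the bridge by the diketone, as securely as in the chosen plan.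
- Weak points: the bromine it installs, at C3 ortho to a hydroxyl, is one that electrophilic bromination would supply anyway. A4 is a labile cyclopentadiene, prone to hydrogen shifts, dimerisation and desilylation by KOt-Bu, and the carbene can add to both double bonds. A5 is not commercial and would most plausibly be made by an oxalate condensation on a glutarate-type tetraester. That is the logic of the chosen plan one carbon short, with a carbene then needed to restore the missing carbon.
- Comparison: the chosen plan builds the six-membered ring directly with all its carbons and uses only stable intermediates. It pays with one extra aromatisation step.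

**Alternative 3: thiophene dioxide and skipped bromodiyne benzannulation.**
- Cut: C1–C6 and C2–C3 in each ring.
- Key step: two molecules of 2,5-dibromo-3,4-dimethoxythiophene 1,1-dioxide A7 would add as dienes to the two bromoalkynes of 1,5-dibromopenta-1,4-diyne A8. Loss of SO2 would give bis(2,3,6-tribromo-4,5-dimethoxyphenyl)methane A6, leaving only demethylation.
- Merits: this is by far the most convergent road. One step would create both rings with all six bromines, all four oxygens and the bridge, and the symmetrical diene allows no regiochemical error. In step count it clearly beats the chosen plan.
- Weak points: thiophene dioxides are electron-poor dienes that want electron-rich or strained partners, and a bromoalkyne is neither. The two methoxy groups make A7 a still less willing diene. The forcing temperatures this implies favour self-dimerisation of A7 and isomerisation or decomposition of A8, a skipped diyne with an acidic CH2. The second cycloaddition must also build a ring carbon flanked by two bromines next to the bridge. Preparing A7 by S-oxidation of a dibrominated, electron-rich thiophene is itself uncertain.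
- Comparison: the chosen plan is several steps longer. In exchange every step is a classical reaction type with close precedent, and the ring-forming step runs under thermodynamic control instead of depending on an electronically mismatched cycloaddition.

Key step: step 4

Assumption: the single isomer 4,4'-methylenediphenol is used, not technical bisphenol F, which is a mixture of positional isomers. All saturated intermediates are carried as mixtures of stereoisomers because every stereocentre is destroyed in step 5.

## Route

Step 1
Reactants: 1 4,4'-methylenediphenol
Product: 2 4,4'-methylenebis(cyclohexan-1-ol), mixture of cis and trans isomers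
Conditions: H2 (50 bar), 5% Rh/C, i-PrOH, 80 °C
Reagents that add atoms: none
Why: Heterogeneous hydrogenation of phenols to cyclohexanols over Rh/C is standard and keeps C–O hydrogenolysis low in a neutral alcohol; the cis/trans isomers need no separation because the carbinol carbons become carboxyl carbons in step 2.

Step 2
Reactants: 2 4,4'-methylenebis(cyclohexan-1-ol)
Product: 3 3,3'-methylenebis(hexanedioic acid), mixture of meso and racemic forms
Conditions: 50% aq. HNO3, NH4VO3 (cat.), 55–65 °C
Reagents that add atoms: nitric acid, O[N+](=O)[O-]; water, O
Why: Nitric acid oxidation of a cyclohexanol to an adipic acid (ketone, α-nitrosation, C1–C2 cleavage), the reaction type that turns 4-alkylcyclohexanols into 3-alkyladipic acids; the C4 substituent makes both α-carbons equivalent, so only the 3-substituted diacid can form. C3 and C3' become stereocentres without control, which is immaterial because both are flattened in step 5.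

Step 3
Reactants: 3 3,3'-methylenebis(hexanedioic acid)
Product: 4 tetraethyl 3,3'-methylenebis(hexanedioate), mixture of diastereomers
Conditions: EtOH, H2SO4 (cat.), toluene, reflux, Dean–Stark
Reagents that add atoms: ethanol, CCO
Why: Fischer esterification of four unhindered aliphatic acids, driven by azeotropic removal of water.

Step 4
Reactants: 4 tetraethyl 3,3'-methylenebis(hexanedioate); 5 diethyl oxalate
Product: 7 tetraethyl 5,5'-methylenebis(2,3-dioxocyclohexane-1,4-dicarboxylate) as its enol tautomers, via open-chain bis(ethoxalyl) tetraester 6 (not isolated)
Conditions: 5 (2.4 equiv), NaOEt (4.5 equiv), EtOH/toluene, 0 °C to 80 °C with distillation of EtOH; then cold 2 M HCl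
Reagents that add atoms: none
Why: Ethoxide reversibly forms the ester enolates of 4, and the less hindered α-carbon of each adipate unit (C5 of the hexanedioate, future ring C3) acylates diethyl oxalate, the only non-enolisable and the most electrophilic ester present, in a crossed Claisen step that gives 6 as its enolate. The other α-carbon of the same unit (C2 of the hexanedioate, next to the branch, future ring C6) then attacks the remaining oxalyl ester carbonyl in a 6-exo-trig Dieckmann-type closure, so that C3–C4 and then C5–C6 form in each ring and both cyclohexane-1,2-dione rings close by the same mode. The closest known reaction is the NaOEt-mediated condensation of dialkyl adipates with dialkyl oxalates to dialkyl 2,3-dioxocyclohexane-1,4-dicarboxylates. Three stereocentres per ring (C1, C3, C6) arise without control; C3 and C6 are enolised in the product and all three are removed in step 5, so no stereocontrol element is needed. Constitutional selectivity is automatic because oxalate is symmetrical and each adipate unit has only two α-carbons, which places the dione para and meta to the bridge and the esters on C3 and C6. The selectivity that must be won is chemoselectivity: closure of each unit onto its own oxalyl group has to beat acylation of a second chain, the five-membered Dieckmann closure within one adipate unit and the six-membered Dieckmann closure between the two acetate arms across the CH2 bridge. It is secured because every Claisen step is reversible under ethoxide while only the desired product binds four equivalents of base as two bis-enolate rings, the largest number of stabilised enolates the system can reach; premixing 4 with a slight excess of 5, using more than four equivalents of NaOEt and distilling off ethanol funnel the equilibria into that sink.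

Step 5
Reactants: 7 tetraethyl 5,5'-methylenebis(2,3-dioxocyclohexane-1,4-dicarboxylate)
Product: 8 tetraethyl 5,5'-methylenebis(2,3-dihydroxyterephthalate)
Conditions: Br2 (2.0 equiv), CHCl3, 0 °C to reflux, dark
Reagents that add atoms: none
Why: Halogenation–dehydrohalogenation aromatisation known for dialkyl 2,3-dioxocyclohexane-1,4-dicarboxylates: Br2 attacks the enol at C3 or C6, HBr is lost into the ring and tautomerisation gives the dihydroxyterephthalate, erasing every stereocentre. One equivalent of Br2 per ring, exclusion of light and the two deactivating esters should hold back benzylic and nuclear bromination; stray nuclear bromination could only occur at C2, where bromine is wanted later.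

Step 6
Reactants: 8 tetraethyl 5,5'-methylenebis(2,3-dihydroxyterephthalate)
Product: 9 5,5'-methylenebis(2,3-dihydroxyterephthalic acid)
Conditions: NaOH, H2O/EtOH, N2, reflux; then HCl to pH 1
Reagents that add atoms: sodium hydroxide, [Na+].[OH-]
Why: Ester saponification by acyl–oxygen cleavage; the hindered ortho-hydroxy esters are expected to need reflux, and exclusion of air protects the catecholate from oxidation before acidification precipitates the tetra-acid.

Step 7
Reactants: 9 5,5'-methylenebis(2,3-dihydroxyterephthalic acid)
Product: 10 bis(2,3,6-tribromo-4,5-dihydroxyphenyl)methane
Conditions: Br2 (6.5 equiv), AcOH/H2O, 20 to 50 °C; then aq. Na2S2O4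
Reagents that add atoms: bromine, BrBr
Why: ipso-Bromodecarboxylation of ortho-hydroxybenzoic acids, the reaction by which salicylic acid gives 2,4,6-tribromophenol in bromine water: Br+ adds at C3 and C6, each ortho to a hydroxyl, and the dienone carboxylic acid loses CO2, while C2–H, para to the C5 hydroxyl, is brominated by ordinary electrophilic substitution. The acidic medium, near-stoichiometric Br2 and the reductive quench should protect the catechols from ortho-quinone formation and limit ipso attack at C1.

## Compound list

1 | 4,4'-methylenediphenol | Oc1ccc(Cc2ccc(O)cc2)cc1 | starting material
2 | 4,4'-methylenebis(cyclohexan-1-ol), cis/trans mixture | OC1CCC(CC2CCC(O)CC2)CC1 | intermediate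
3 | 3,3'-methylenebis(hexanedioic acid), meso/racemic mixture | OC(=O)CCC(CC(=O)O)CC(CCC(=O)O)CC(=O)O | intermediate
4 | tetraethyl 3,3'-methylenebis(hexanedioate), mixture of diastereomers | CCOC(=O)CCC(CC(=O)OCC)CC(CCC(=O)OCC)CC(=O)OCC | intermediate
5 | diethyl oxalate | CCOC(=O)C(=O)OCC | starting material
6 | tetraethyl 3,3'-methylenebis[5-(2-ethoxy-2-oxoacetyl)hexanedioate], open-chain bis(ethoxalyl) tetraester, stereocentres unassigned, not isolated | CCOC(=O)C(C(=O)C(=O)OCC)CC(CC(=O)OCC)CC(CC(C(=O)C(=O)OCC)C(=O)OCC)CC(=O)OCC | intermediate
7 | tetraethyl 5,5'-methylenebis(2,3-dioxocyclohexane-1,4-dicarboxylate), drawn as the keto form, labile stereocentres unassigned | CCOC(=O)C1CC(CC2CC(C(=O)OCC)C(=O)C(=O)C2C(=O)OCC)C(C(=O)OCC)C(=O)C1=O | intermediate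
8 | tetraethyl 5,5'-methylenebis(2,3-dihydroxyterephthalate) | CCOC(=O)c1cc(Cc2cc(C(=O)OCC)c(O)c(O)c2C(=O)OCC)c(C(=O)OCC)c(O)c1O | intermediate
9 | 5,5'-methylenebis(2,3-dihydroxyterephthalic acid) | OC(=O)c1cc(Cc2cc(C(=O)O)c(O)c(O)c2C(=O)O)c(C(=O)O)c(O)c1O | intermediate
10 | bis(2,3,6-tribromo-4,5-dihydroxyphenyl)methane | Oc1c(O)c(Br)c(Cc2c(Br)c(O)c(O)c(Br)c2Br)c(Br)c1Br | target

## Step count and risks

Total steps: 7. Longest linear sequence: 7 steps (1 to 10).

**Step 4 (key step).** The most likely failure is cross-condensation:
- an oxalate bridging two chains;
- the six-membered Dieckmann closure between the two acetate arms across the CH2 bridge;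
- the five-membered Dieckmann closure within one adipate unit;
- a sluggish second closure at the hindered α-carbon next to the branch.

Any of these would leave oligomeric or wrongly cyclised material in place of two clean ring closures. The fallback keeps the oxalate disconnection but applies it to one adipate unit at a time, which removes every cross-unit pathway. It sets out from 5. Condensation of 5 with commercial diethyl adipate under the same NaOEt conditions should give diethyl 2,3-dioxocyclohexane-1,4-dicarboxylate F1. Br2 in CHCl3 should aromatise it to diethyl 2,3-dihydroxyterephthalate F2. Two molecules of F2 would then be joined with paraformaldehyde in H2SO4/AcOH, by hydroxymethylation para to a phenolic hydroxyl and Friedel–Crafts alkylation of a second ring, the reaction type that converts salicylic acid into methylenedisalicylic acid. This returns to the route at 8. The price is that the bridge must then stop at the dimer although each ring of 8 keeps one free position para to a hydroxyl, so F2 would be used in excess and recycled. That is why the main route carries the bridge from the start.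

**Step 7.** Three processes threaten it: oxidation of the catechols by bromine, ipso attack at C1 with cleavage of the diarylmethane link, and incomplete replacement of the carboxyl groups on the deactivated rings. The fallback separates loss of CO2 from halogenation. It sets out from 9. Protodecarboxylation with Cu2O and 1,10-phenanthroline in NMP/quinoline at 170 °C under N2 should give 4,4'-methylenebis(benzene-1,2-diol) F3. Exhaustive bromination of F3 with Br2 in AcOH, the way catechol is taken to tetrabromocatechol, followed by a Na2S2O4 quench, returns to the route at 10.

**Step 2.** The oxidation may overrun with loss of chain carbons as CO2, giving shortened acids, or attack the tertiary C–H, and the water-soluble tetra-acid may be hard to free from such by-products. The fallback cleaves an alkene instead of an alcohol. It sets out from 2. Dehydration with POCl3 in pyridine, an E2 elimination of the dichlorophosphate that avoids carbocation migration, should give 4,4'-methylenebis(cyclohex-1-ene) F4. Ozonolysis with oxidative work-up (O3, CH2Cl2/MeOH, −78 °C; then H2O2, HCO2H) cleaves each ring to the same 3-substituted adipic acid and returns to the route at 3.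

**Step 5.** Dehydrogenation may be accompanied by partial bromination of the ring at C2 or by incomplete loss of HBr, giving mixtures that are hard to separate. The fallback accepts the ring bromination and drives it to completion. It sets out from 7. Excess Br2 in AcOH should give tetraethyl 5,5'-methylenebis(6-bromo-2,3-dihydroxyterephthalate) F5. Saponification with NaOH under N2 should give 5,5'-methylenebis(6-bromo-2,3-dihydroxyterephthalic acid) F6. Bromine in aqueous AcOH then has only the four bromodecarboxylations left to perform, and the sequence returns to the route at 10.

## Further compounds

F1 | step 4 | diethyl 2,3-dioxocyclohexane-1,4-dicarboxylate | CCOC(=O)C1CCC(C(=O)OCC)C(=O)C1=O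
F2 | step 4 | diethyl 2,3-dihydroxyterephthalate | CCOC(=O)c1ccc(C(=O)OCC)c(O)c1O
F3 | step 7 | 4,4'-methylenebis(benzene-1,2-diol) | Oc1ccc(Cc2ccc(O)c(O)c2)cc1O
F4 | step 2 | 4,4'-methylenebis(cyclohex-1-ene) | C1=CCC(CC2CCC=CC2)CC1
F5 | step 5 | tetraethyl 5,5'-methylenebis(6-bromo-2,3-dihydroxyterephthalate) | CCOC(=O)c1c(Br)c(Cc2c(Br)c(C(=O)OCC)c(O)c(O)c2C(=O)OCC)c(C(=O)OCC)c(O)c1O
F6 | step 5 | 5,5'-methylenebis(6-bromo-2,3-dihydroxyterephthalic acid) | OC(=O)c1c(Br)c(Cc2c(Br)c(C(=O)O)c(O)c(O)c2C(=O)O)c(C(=O)O)c(O)c1O
A1 | alternative 1 | bis(2,3-dibromo-4,5-dimethoxyphenyl)methane | COc1cc(Cc2cc(OC)c(OC)c(Br)c2Br)c(Br)c(Br)c1OC
A2 | alternative 1 | bis[4,5-dimethoxy-2-(trifluoromethanesulfonyloxy)-3-(trimethylsilyl)phenyl]methane | COc1cc(Cc2cc(OC)c(OC)c([Si](C)(C)C)c2OS(=O)(=O)C(F)(F)F)c(OS(=O)(=O)C(F)(F)F)c([Si](C)(C)C)c1OC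
A3 | alternative 2 | bis(3-bromo-4,5-dihydroxyphenyl)methane | Oc1cc(Cc2cc(O)c(O)c(Br)c2)cc(Br)c1O
A4 | alternative 2 | bis[3,4-bis(trimethylsilyloxy)cyclopenta-2,4-dien-1-yl]methane | C[Si](C)(C)OC1=CC(CC2C=C(O[Si](C)(C)C)C(O[Si](C)(C)C)=C2)C=C1O[Si](C)(C)C
A5 | alternative 2 | 4,4'-methylenebis(cyclopentane-1,2-dione) | O=C1CC(CC2CC(=O)C(=O)C2)CC1=O
A6 | alternative 3 | bis(2,3,6-tribromo-4,5-dimethoxyphenyl)methane | COc1c(OC)c(Br)c(Cc2c(Br)c(OC)c(OC)c(Br)c2Br)c(Br)c1Br
A7 | alternative 3 | 2,5-dibromo-3,4-dimethoxythiophene 1,1-dioxide | COC1=C(Br)S(=O)(=O)C(Br)=C1OC
A8 | alternative 3 | 1,5-dibromopenta-1,4-diyne | BrC#CCC#CBr
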